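**Retrosynthetic overview**
1. Licoleafol ⇐ fluoride removal of four aryl silyl ethers ⇐ (E)-selective SeO2 hydroxylation of the prenyl group of a tetrasilylated (2S)-8-prenyleriodictyol. Rings A and B are bought as arenes, and ring C is the only ring built.
2. Ring C ⇐ cut C3–C4 together with C2–H. This is an enantioselective rhodium-catalysed intramolecular hydroacylation of an achiral isomer, a 2-(1-arylvinyloxy)benzaldehyde. In it C4 is a formyl group (aldehyde level) and C2=C3 is an enol ether (C2 at ketone level).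
3. Enabling feature: the chain O1–C2(H)(ring B)–C3H2–C4(=O) of ring C hangs on the adjacent ring A carbons C8a and C4a. O1 can therefore hold a 1,1-disubstituted C2=C3 enol ether directly beside the formyl C4–H. Adding C4–H across C2=C3 makes C3–C4, the C4 ketone, C2–H and the only stereocenter at once.
4. Enol ether ⇐ E2 loss of HCl from a 2-chloro-1-arylethyl aryl ether ⇐ Mitsunobu union of the ring A phenol with a ring B chlorohydrin (from 2-chloro-3',4'-dihydroxyacetophenone).
5. Ring A phenol ⇐ C-prenylation of symmetric 2,4,6-trihydroxybenzaldehyde (C3 and C5 are equivalent, so no 8-versus-6 question arises). A sterically guided bis-silylation then leaves only the future O1 free.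

Key step: step 7

Assumption: the structure is taken exactly as drawn, with C3 as CH2, configuration (2S), and an (E)-4-hydroxy-3-methylbut-2-enyl chain at C8.
Assumption: the enantiomer of DTBM-SEGPHOS is chosen to deliver hydride to the face of C2 that leads to (2S). A test run shows which one does so.

**Step 1**
Reactants: 1 2,4,6-trihydroxybenzaldehyde; 2 prenyl bromide (1-bromo-3-methylbut-2-ene)
Product: 3 2,4,6-trihydroxy-3-(3-methylbut-2-en-1-yl)benzaldehyde
Conditions: KOH (1.0 equiv), H2O, slow addition of 2, 0 °C to rt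
Reagents that add atoms: none
Why: Phenolate C-alkylation (SN2) of the ambident acylphloroglucinol anion in water, where hydrogen bonding to the phenoxide oxygens steers the soft allylic bromide to carbon, and because C3 and C5 of 1 are equivalent only one mono-C-prenyl product can form.

**Step 2**
Reactants: 3 2,4,6-trihydroxy-3-(3-methylbut-2-en-1-yl)benzaldehyde
Product: 4 4,6-bis(tert-butyldimethylsilyloxy)-2-hydroxy-3-(3-methylbut-2-en-1-yl)benzaldehyde
Conditions: TBSCl (2.1 equiv), imidazole, CH2Cl2–DMF, 0 °C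
Reagents that add atoms: tert-butyldimethylsilyl chloride, CC(C)(C)[Si](C)(C)Cl
Why: Standard silyl ether formation should take the unchelated 4-OH first and then the less crowded 6-OH, leaving free the 2-OH that is wedged between the prenyl and formyl groups and hydrogen-bonded to the formyl oxygen.

**Step 3**
Reactants: 5 2-chloro-1-(3,4-dihydroxyphenyl)ethan-1-one
Product: 6 1-[3,4-bis(tert-butyldimethylsilyloxy)phenyl]-2-chloroethan-1-one
Conditions: TBSCl (2.3 equiv), iPr2NEt, DMF, 0 °C to rt
Reagents that add atoms: tert-butyldimethylsilyl chloride, CC(C)(C)[Si](C)(C)Cl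
Why: Routine silylation of a catechol, run with a hindered amine base that should not be alkylated by the phenacyl chloride.

**Step 4**
Reactants: 6 1-[3,4-bis(tert-butyldimethylsilyloxy)phenyl]-2-chloroethan-1-one
Product: 7 rac-1-[3,4-bis(tert-butyldimethylsilyloxy)phenyl]-2-chloroethan-1-ol
Conditions: NaBH4, THF–EtOH, −20 to 0 °C; aq NH4Cl
Reagents that add atoms: none
Why: Borohydride 1,2-reduction of an α-chloro ketone at low temperature should stop at the chlorohydrin without epoxide closure, and the carbinol center is left racemic on purpose because step 6 erases it.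

**Step 5**
Reactants: 4 4,6-bis(tert-butyldimethylsilyloxy)-2-hydroxy-3-(3-methylbut-2-en-1-yl)benzaldehyde; 7 rac-1-[3,4-bis(tert-butyldimethylsilyloxy)phenyl]-2-chloroethan-1-ol
Product: 8 rac-2-{1-[3,4-bis(tert-butyldimethylsilyloxy)phenyl]-2-chloroethoxy}-4,6-bis(tert-butyldimethylsilyloxy)-3-(3-methylbut-2-en-1-yl)benzaldehyde
Conditions: PPh3, DIAD, toluene (concentrated), 0 °C to rt
Reagents that add atoms: none
Why: Mitsunobu reaction in which the acidic ortho-formyl phenol, the only free OH of 4, displaces the oxyphosphonium ion of the secondary benzylic alcohol, a coupling well known for phenols with halohydrins, and the configuration of the new center is irrelevant here.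

**Step 6**
Reactants: 8 rac-2-{1-[3,4-bis(tert-butyldimethylsilyloxy)phenyl]-2-chloroethoxy}-4,6-bis(tert-butyldimethylsilyloxy)-3-(3-methylbut-2-en-1-yl)benzaldehyde
Product: 9 2-({1-[3,4-bis(tert-butyldimethylsilyloxy)phenyl]ethenyl}oxy)-4,6-bis(tert-butyldimethylsilyloxy)-3-(3-methylbut-2-en-1-yl)benzaldehyde (achiral)
Conditions: KOtBu (1.3 equiv), THF, −20 to 0 °C; chromatography on Et3N-washed silica
Reagents that add atoms: none
Why: E2 dehydrochlorination of a 2-chloroethyl aryl ether, the classical entry to aryl vinyl ethers, is helped here by the benzylic, oxygen-bearing C–H, which is the only hydrogen β to chloride, while the formyl group has no α-hydrogen for the base to attack.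

**Step 7**
Reactants: 9 2-({1-[3,4-bis(tert-butyldimethylsilyloxy)phenyl]ethenyl}oxy)-4,6-bis(tert-butyldimethylsilyloxy)-3-(3-methylbut-2-en-1-yl)benzaldehyde
Product: 10 (2S)-2-[3,4-bis(tert-butyldimethylsilyloxy)phenyl]-5,7-bis(tert-butyldimethylsilyloxy)-8-(3-methylbut-2-en-1-yl)chroman-4-one
Conditions: [Rh(cod)Cl]2 (2.5 mol %), DTBM-SEGPHOS (5 mol %; the antipode that gives the (2S) product), Na[B(3,5-(CF3)2C6H3)4] (5 mol %), dry 1,4-dioxane, 60 °C, argon
Reagents that add atoms: none
Why: Proposed new method: the cationic monovalent rhodium bisphosphine complex inserts into the formyl C4–H bond of 9 to give an acyl hydride of trivalent rhodium, the neighbouring enol ether C2=C3 binds, hydride migrates to C2 while rhodium takes the terminal C3 (seven-membered acyl rhodacycle), and reductive elimination forms C3–C4 and frees the catalyst. The closest known reaction type is the enantioselective, endo-selective rhodium-catalysed intramolecular hydroacylation of 1,1-disubstituted alkenes, which turns ortho-allylbenzaldehydes into 3-substituted tetralones and N-(1-arylvinyl)indole-2-carbaldehydes into β-aryl cyclic ketones; what has not been shown is an aryl 1-arylvinyl ether as the alkene partner in a six-ring closure. Ring C closes in a formal 6-endo-trig mode, with C4 bonding to the CH2 terminus of an alkene that lies inside the new ring. The only stereocenter, C2, is created in the hydride transfer, and its configuration is controlled by the axially chiral bisphosphine, whose pocket should let only one enantiotopic face of the flat enol ether bind next to Rh–H. The step needs endo over exo regioselectivity (exo closure would put the acyl group on C2 and give a 2-aryl-2-methylbenzofuran-3-one); this is secured by the 1,1-disubstitution, since exo insertion demands a tertiary alkyl–rhodium bond, and by the O1 lone pair, which polarises C3 toward the metal and C2 toward hydride. It also needs chemoselectivity over the prenyl alkene, alkene isomerisation and decarbonylation, secured because the prenyl group is trisubstituted and meta to the formyl group and so out of reach, because C2 carries no further C–H for chain walking, and because O1 is buttressed between the C8 prenyl and C4a formyl groups so that the enol ether is held against the metal.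

**Step 8**
Reactants: 10 (2S)-2-[3,4-bis(tert-butyldimethylsilyloxy)phenyl]-5,7-bis(tert-butyldimethylsilyloxy)-8-(3-methylbut-2-en-1-yl)chroman-4-one
Product: 11 (2S)-2-[3,4-bis(tert-butyldimethylsilyloxy)phenyl]-5,7-bis(tert-butyldimethylsilyloxy)-8-[(E)-4-hydroxy-3-methylbut-2-en-1-yl]chroman-4-one
Conditions: SeO2 (0.3 equiv), t-BuOOH (3 equiv, in decane), CH2Cl2, 0 °C to rt, stopped before over-oxidation sets in
Reagents that add atoms: tert-butyl hydroperoxide (terminal oxygen source), CC(C)(C)OO; selenium dioxide (oxygen carrier), O=[Se]=O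
Why: Riley allylic oxidation, in which the ene reaction at the more substituted alkene terminus and the following [2,3]-sigmatropic shift deliver oxygen to the methyl group trans to the chain and so fix the (E)-geometry, while the cold, weakly acidic medium should leave C2 and the C3 methylene untouched.

**Step 9**
Reactants: 11 (2S)-2-[3,4-bis(tert-butyldimethylsilyloxy)phenyl]-5,7-bis(tert-butyldimethylsilyloxy)-8-[(E)-4-hydroxy-3-methylbut-2-en-1-yl]chroman-4-one
Product: 12 licoleafol, (2S)-2-(3,4-dihydroxyphenyl)-5,7-dihydroxy-8-[(E)-4-hydroxy-3-methylbut-2-en-1-yl]chroman-4-one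
Conditions: Et3N·3HF (excess), THF, 0 °C to rt; work-up at pH 5–6
Reagents that add atoms: none
Why: Fluoride cleavage of the four aryl silyl ethers in a slightly acidic medium avoids free phenoxides and hence the retro-oxa-Michael ring opening that would racemise C2, and it should leave the allylic alcohol and the alkene alone.

**Compound list**
1 | 2,4,6-trihydroxybenzaldehyde | O=Cc1c(O)cc(O)cc1O | starting material
2 | prenyl bromide (1-bromo-3-methylbut-2-ene) | CC(C)=CCBr | starting material
3 | 2,4,6-trihydroxy-3-(3-methylbut-2-en-1-yl)benzaldehyde | CC(C)=CCc1c(O)cc(O)c(C=O)c1O | intermediate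
4 | 4,6-bis(tert-butyldimethylsilyloxy)-2-hydroxy-3-(3-methylbut-2-en-1-yl)benzaldehyde | CC(C)=CCc1c(O[Si](C)(C)C(C)(C)C)cc(O[Si](C)(C)C(C)(C)C)c(C=O)c1O | intermediate
5 | 2-chloro-1-(3,4-dihydroxyphenyl)ethan-1-one | O=C(CCl)c1ccc(O)c(O)c1 | starting material
6 | 1-[3,4-bis(tert-butyldimethylsilyloxy)phenyl]-2-chloroethan-1-one | O=C(CCl)c1ccc(O[Si](C)(C)C(C)(C)C)c(O[Si](C)(C)C(C)(C)C)c1 | intermediate
7 | rac-1-[3,4-bis(tert-butyldimethylsilyloxy)phenyl]-2-chloroethan-1-ol | OC(CCl)c1ccc(O[Si](C)(C)C(C)(C)C)c(O[Si](C)(C)C(C)(C)C)c1 | intermediate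
8 | rac-2-{1-[3,4-bis(tert-butyldimethylsilyloxy)phenyl]-2-chloroethoxy}-4,6-bis(tert-butyldimethylsilyloxy)-3-(3-methylbut-2-en-1-yl)benzaldehyde | CC(C)=CCc1c(O[Si](C)(C)C(C)(C)C)cc(O[Si](C)(C)C(C)(C)C)c(C=O)c1OC(CCl)c1ccc(O[Si](C)(C)C(C)(C)C)c(O[Si](C)(C)C(C)(C)C)c1 | intermediate
9 | 2-({1-[3,4-bis(tert-butyldimethylsilyloxy)phenyl]ethenyl}oxy)-4,6-bis(tert-butyldimethylsilyloxy)-3-(3-methylbut-2-en-1-yl)benzaldehyde | CC(C)=CCc1c(O[Si](C)(C)C(C)(C)C)cc(O[Si](C)(C)C(C)(C)C)c(C=O)c1OC(=C)c1ccc(O[Si](C)(C)C(C)(C)C)c(O[Si](C)(C)C(C)(C)C)c1 | intermediate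
10 | (2S)-2-[3,4-bis(tert-butyldimethylsilyloxy)phenyl]-5,7-bis(tert-butyldimethylsilyloxy)-8-(3-methylbut-2-en-1-yl)chroman-4-one | CC(C)=CCc1c(O[Si](C)(C)C(C)(C)C)cc(O[Si](C)(C)C(C)(C)C)c2c1O[C@H](c1ccc(O[Si](C)(C)C(C)(C)C)c(O[Si](C)(C)C(C)(C)C)c1)CC2=O | intermediate
11 | (2S)-2-[3,4-bis(tert-butyldimethylsilyloxy)phenyl]-5,7-bis(tert-butyldimethylsilyloxy)-8-[(E)-4-hydroxy-3-methylbut-2-en-1-yl]chroman-4-one | C/C(=C\Cc1c(O[Si](C)(C)C(C)(C)C)cc(O[Si](C)(C)C(C)(C)C)c2c1O[C@H](c1ccc(O[Si](C)(C)C(C)(C)C)c(O[Si](C)(C)C(C)(C)C)c1)CC2=O)CO | intermediate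
12 | licoleafol, (2S)-2-(3,4-dihydroxyphenyl)-5,7-dihydroxy-8-[(E)-4-hydroxy-3-methylbut-2-en-1-yl]chroman-4-one | C/C(=C\Cc1c(O)cc(O)c2c1O[C@H](c1ccc(O)c(O)c1)CC2=O)CO | target

**Step count**
Total steps: 9. Longest linear sequence: 7 (steps 1, 2, 5, 6, 7, 8, 9).

**Steps most likely to fail**

*Step 7.* Four things may go wrong:
- hydride insertion with the reverse regiochemistry, followed by exo closure;
- decarbonylation of the acyl rhodium hydride with loss of the catalyst;
- hydrolysis or aldol-type closure of the enol ether at the Lewis-acidic cation;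
- poor facial selectivity.

The fallback uses known chemistry, makes the same C3–C4 ring closure, and sets the stereocenter beforehand. It sets out from 6 and 4 and comes back at 10.
- Ketone 6 is reduced by Noyori asymmetric transfer hydrogenation (RuCl[(R,R)-TsDPEN](p-cymene), HCO2H–Et3N) to (S)-1-[3,4-bis(tert-butyldimethylsilyloxy)phenyl]-2-chloroethan-1-ol F1.
- A Mitsunobu reaction of F1 with phenol 4 (PPh3, DIAD, toluene, 0 °C) proceeds with inversion to the (R)-chloro ether F2, the single enantiomer of 8.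
- Finkelstein exchange (NaI, acetone, reflux) gives the (R)-iodo ether F3.
- With Bu3SnH and AIBN in benzene at 80 °C, the primary C3 radical adds 6-exo to the formyl carbon C4. This mode is known from radical cyclisations onto aldehydes and from the chroman-4-one-forming cascades of 2-(allyloxy)benzaldehydes. The product is the (2S)-flavan-4-ol F4, as a mixture at C4.
- Dess–Martin oxidation (NaHCO3, CH2Cl2) of F4 returns to 10.

*Step 6.* Aryl silyl groups may be lost to tert-butoxide, or the good aryloxide leaving group may be expelled in place of chloride. The fallback replaces base-induced E2 by a neutral syn elimination. It sets out from 8 and comes back at 9.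
- Chloride 8 is displaced by NaSePh in DMF at rt to give the phenyl selenide F5. The NaSePh is preformed from PhSeSePh and NaH, so that no hydride reductant meets the aldehyde.
- F5 is oxidised with mCPBA (1 equiv, CH2Cl2, −78 °C) to the selenoxide F6.
- On warming to rt in the presence of iPr2NH, F6 eliminates toward its only β-hydrogen and gives 9.

*Step 8.* Over-oxidation to the aldehyde level, incomplete conversion, or oxidation next to the C4 ketone may occur. The fallback rebuilds the alkene instead of oxidising a C–H bond. It sets out from 10 and comes back at 11.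
- Upjohn dihydroxylation (OsO4 cat., NMO, acetone–H2O) of the only alkene gives the side-chain diol F7.
- NaIO4 cleavage of F7 gives the C8 arylacetaldehyde F8.
- Wittig reaction of F8 with the stabilised ylide 2-(triphenylphosphoranylidene)propanal (toluene, 60 °C) gives the (E)-enal F9.
- NaBH4 in THF–EtOH at −78 °C reduces the aldehyde in preference to the hindered, electron-rich C4 aryl ketone and gives 11.

**Further compounds**
F1 | step 7 | (S)-1-[3,4-bis(tert-butyldimethylsilyloxy)phenyl]-2-chloroethan-1-ol | O[C@@H](c1ccc(O[Si](C)(C)C(C)(C)C)c(O[Si](C)(C)C(C)(C)C)c1)CCl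
F2 | step 7 | 2-{(1R)-1-[3,4-bis(tert-butyldimethylsilyloxy)phenyl]-2-chloroethoxy}-4,6-bis(tert-butyldimethylsilyloxy)-3-(3-methylbut-2-en-1-yl)benzaldehyde | CC(C)=CCc1c(O[Si](C)(C)C(C)(C)C)cc(O[Si](C)(C)C(C)(C)C)c(C=O)c1O[C@H](c1ccc(O[Si](C)(C)C(C)(C)C)c(O[Si](C)(C)C(C)(C)C)c1)CCl
F3 | step 7 | 2-{(1R)-1-[3,4-bis(tert-butyldimethylsilyloxy)phenyl]-2-iodoethoxy}-4,6-bis(tert-butyldimethylsilyloxy)-3-(3-methylbut-2-en-1-yl)benzaldehyde | CC(C)=CCc1c(O[Si](C)(C)C(C)(C)C)cc(O[Si](C)(C)C(C)(C)C)c(C=O)c1O[C@H](c1ccc(O[Si](C)(C)C(C)(C)C)c(O[Si](C)(C)C(C)(C)C)c1)CI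
F4 | step 7 | (2S)-2-[3,4-bis(tert-butyldimethylsilyloxy)phenyl]-5,7-bis(tert-butyldimethylsilyloxy)-8-(3-methylbut-2-en-1-yl)chroman-4-ol (both C4 epimers) | CC(C)=CCc1c(O[Si](C)(C)C(C)(C)C)cc(O[Si](C)(C)C(C)(C)C)c2c1O[C@H](c1ccc(O[Si](C)(C)C(C)(C)C)c(O[Si](C)(C)C(C)(C)C)c1)CC2O
F5 | step 6 | rac-2-{1-[3,4-bis(tert-butyldimethylsilyloxy)phenyl]-2-(phenylselanyl)ethoxy}-4,6-bis(tert-butyldimethylsilyloxy)-3-(3-methylbut-2-en-1-yl)benzaldehyde | CC(C)=CCc1c(O[Si](C)(C)C(C)(C)C)cc(O[Si](C)(C)C(C)(C)C)c(C=O)c1OC(C[Se]c1ccccc1)c1ccc(O[Si](C)(C)C(C)(C)C)c(O[Si](C)(C)C(C)(C)C)c1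
F6 | step 6 | selenoxide of F5 (not isolated) | CC(C)=CCc1c(O[Si](C)(C)C(C)(C)C)cc(O[Si](C)(C)C(C)(C)C)c(C=O)c1OC(C[Se](=O)c1ccccc1)c1ccc(O[Si](C)(C)C(C)(C)C)c(O[Si](C)(C)C(C)(C)C)c1
F7 | step 8 | (2S)-2-[3,4-bis(tert-butyldimethylsilyloxy)phenyl]-5,7-bis(tert-butyldimethylsilyloxy)-8-(2,3-dihydroxy-3-methylbutyl)chroman-4-one (both carbinol epimers) | CC(C)(O)C(O)Cc1c(O[Si](C)(C)C(C)(C)C)cc(O[Si](C)(C)C(C)(C)C)c2c1O[C@H](c1ccc(O[Si](C)(C)C(C)(C)C)c(O[Si](C)(C)C(C)(C)C)c1)CC2=O
F8 | step 8 | 2-{(2S)-2-[3,4-bis(tert-butyldimethylsilyloxy)phenyl]-5,7-bis(tert-butyldimethylsilyloxy)-4-oxochroman-8-yl}acetaldehyde | O=CCc1c(O[Si](C)(C)C(C)(C)C)cc(O[Si](C)(C)C(C)(C)C)c2c1O[C@H](c1ccc(O[Si](C)(C)C(C)(C)C)c(O[Si](C)(C)C(C)(C)C)c1)CC2=O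
F9 | step 8 | (E)-4-{(2S)-2-[3,4-bis(tert-butyldimethylsilyloxy)phenyl]-5,7-bis(tert-butyldimethylsilyloxy)-4-oxochroman-8-yl}-2-methylbut-2-enal | C/C(=C\Cc1c(O[Si](C)(C)C(C)(C)C)cc(O[Si](C)(C)C(C)(C)C)c2c1O[C@H](c1ccc(O[Si](C)(C)C(C)(C)C)c(O[Si](C)(C)C(C)(C)C)c1)CC2=O)C=O
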